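In a one-step world Z and L join mole for mole on E to give G, so the ceiling on G is 90.0%, the smaller of the charges of Z and L divided by the charge of Z.

all flasks: Z 0.046 M

| run | L | E | temperature | remark | time |
|---|---|---|---|---|---|
| red | 0.0414 M | 0.34 mM | −5 °C | run made earlier |  |
| amber | 0.0414 M | 0.53 mM | 8 °C | run made earlier |  |
| ochre | 0.083 M | 0.24 mM | −5 °C | run made earlier |  |
| north-west | 0.0414 M | 0.24 mM | 0 °C |  | 25 d |
| east | 0.0414 M | 0.24 mM |  | at 0 °C until 20 d, from then on at 15 °C | 25 d |
| north | 0.0414 M | 0.24 mM | 15 °C |  | 25 d |

- the earlier runs were read with a standard deviation of 0.3 percentage points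

- red (time / d: G / %): 1.67: 35.8; 3.00: 57.0; 6.00: 77.2; 10.0: 85.8; 20.0: 89.7
- amber (time / d: G / %): 4.00: 86.6; 8.00: 89.2; 12.0: 89.6; 15.0: 89.7; 20.0: 89.5
- ochre (time / d: G / %): 1.67: 33.2; 5.00: 74.8; 10.0: 93.8; 15.0: 98.3; 20.0: 99.8

(standard deviation of a reading: 0.3 percentage points)

- the flask that comes out highest in amount of G, in percent of the Z charged, or "all alike" when all lie within 1.5 percentage points (north-west / east / north / all alike)
- G at the end, in percent of the Z charged, north-west
- G at the end, in percent of the Z charged, east
- G at the end, in percent of the Z charged, north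

I turn the settings one at a time. L comes first. Red ends at 89.7%, while ochre, with 0.083 M of L, ends at 99.8% against a ceiling of 100%. So I take L as the limiting reagent in the new flasks.

E and warmth should change the speed of the approach, not its height: amber differs from red in both, yet reads 89.7% late on. Taking the approach as exponential, red's reading at 3.00 d gives a rate constant of 0.334 d⁻¹. Scaled in proportion to E, that becomes 0.236 d⁻¹ at 0.24 mM.

Amber's reading at 4.00 d gives 0.819 d⁻¹, which per unit of E is 1.57 times red's. North, at 15 °C, is warmer than amber, so that flask is an extrapolation.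

Time comes last: 25 d is 5.90 time constants, which puts north-west at 89.8%. East and north get more warmth, so I put them at the ceiling and call the three alike, since the gap of 0.20 points is smaller than the margin.

The forecast says all alike, with 89.7% for north-west, 89.7% for east and 89% for north, a flask that “should also finish”, and that last value lies below my ceiling.

The flasks give 89.6% for north-west, 89.8% for east and 90.0% for north, which is all alike.

    L + E + J → E + G (k = 153 M⁻² min⁻¹, Ea = 38.0 kJ mol⁻¹)
    Z + E ⇌ E + J (K = 1.70, k = 1.43 M⁻¹ min⁻¹, Ea = 50.0 kJ mol⁻¹, ΔH = −42.0 kJ mol⁻¹)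
    (constants at 0 °C)

North stands at the ceiling of 90.0% with 90.0%. Now take north-west's recipe with 0.18 M of Z instead. L is then 0.230 equiv to Z, and the same reckoning gives a ceiling of 23.0%. That neighbour ends at 23.0% of G after 25.0 d, with L at 0% of its own charge. The rest of its Z stands as free Z, 28.5%, and as J, 48.5%, the larger share of the three.

The numbers in the tables come from a simulation with made-up constants.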